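**Plan**

1. Cuts: in the tetrahydrofuran, the C8–C9 and O–C16 bonds (the C14–O bond of the ortho ester closes in the same flask). This divides the target into a ring-A spiro-lactone carrying C7–O and C8, made from (S)-carvone, and a bicyclic bis-lactone carrying C9–C19, made from methyl hydrogen (R)-3-methylglutarate.
2. Enabling feature: the tetrahydrofuran is a γ-butyrolactone at the ortho ester oxidation level. C9 is the α-carbon of the acyl carbon C16, and C7(O)–C8 is what an epoxide leaves behind. The 1,4-relation between the oxygen on C7 and the oxygens on C16 is dissonant, so C8 is made a sulfur-stabilised cation that carries its own oxygen nucleophile on C7.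
3. Forward, left half: carvone, hydration, Luche reduction, hydroboration/oxidation (ring A); formylation, Michael addition, reduction (spiro-δ-lactone); Corey–Chaykovsky epoxide, thiolate opening, α-chloro sulfide.
4. Forward, right half: 4-methyl-δ-valerolactone aldol with 2,2-dimethoxypropanal, lactone switch to γ-pseudo-ester plus δ-lactone, α-methylenation, 1,4-hydrosilylation to the C9 ketene acetal. Then union with cage closure, desulfurisation, desilylation.
5. Stereochemistry: C5 from carvone; C3 by Luche reduction; C2 by hydroboration anti to the C3 oxygen; C6 by Michael addition anti to the side chain; C7 by axial methylene transfer; C10 from the glutarate; C11 and C19 by the lactone aldol; C9, C16 and C14 in the key step, under control of the bicycle and the tethers.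

Key step: step 20

Remark on numbering (used throughout, not IUPAC): ring A is C2 (CH–CH3), C3 (CH–OH), C4 (CH2), C5 (CH–CMe2OH), C6 (spiro carbon), C7 (C–O). C8 is the tetrahydrofuran CH2, C9 the quaternary C–CH3, C10 the CH–CH3, C11 the CH next to the γ-lactone carbonyl C12, C14 the ketal carbon bearing CH3, C16 the ortho ester carbon, C19 the O–CH.

Remark on mixtures: the C14 anomers (22–30), the lactol carbon of 23, C9 in 25 and 26, and the sulfur-bearing C8 (14, 29–31) are carried as mixtures. These centres are planarised or removed later, so their SMILES leave them undefined.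

**Route**

Step 1
Reactants: 1 (S)-(+)-carvone
Product: 2 (5S)-5-(2-hydroxypropan-2-yl)-2-methylcyclohex-2-en-1-one
Conditions: 50% aq H2SO4, 0 °C
Reagents that add atoms: water, O
Why: Acid-catalysed Markovnikov hydration should act only on the isopropenyl group (tertiary cation), the conjugated ring alkene being deactivated; no new stereocentre.

Step 2
Reactants: 2 hydroxy enone
Product: 3 (1S,5S)-5-(2-hydroxypropan-2-yl)-2-methylcyclohex-2-en-1-ol
Conditions: NaBH4, CeCl3·7H2O, MeOH, −78 → 0 °C
Reagents that add atoms: none
Why: Luche 1,2-reduction; axial hydride delivery to the half-chair with the C5 side chain equatorial should give the pseudo-equatorial alcohol cis to the side chain (C3).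

Step 3
Reactants: 3 cis diol
Product: 4 bis(triethylsilyl) ether of 3
Conditions: Et3SiOTf, 2,6-lutidine, CH2Cl2, −78 → 0 °C
Reagents that add atoms: triethylsilyl trifluoromethanesulfonate, CC[Si](CC)(CC)OS(=O)(=O)C(F)(F)F
Why: Silyl triflate silylation of the secondary allylic and the tertiary alcohol; both ethers are meant to last to step 22.

Step 4
Reactants: 4 bis(silyl) ether
Product: 5 ring-A alcohol (C7–OH; C2 methyl cis to the C3 silyloxy group and to the C5 side chain, C7 hydroxyl trans to them)
Conditions: BH3·THF, THF, 0 °C → rt; then NaOH, H2O2, 0 °C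
Reagents that add atoms: hydrogen peroxide, OO
Why: Hydroboration–oxidation; boron should add to the less substituted C7 on the face opposite to the allylic silyloxy group and the C5 side chain, so hydrogen reaches C2 anti to them and the C2 methyl ends cis to the C3 oxygen (the C7 carbinol centre is erased in step 5).

Step 5
Reactants: 5 ring-A alcohol
Product: 6 ring-A ketone (C7 ketone; 2-methyl, 3-silyloxy and 5-substituent all cis)
Conditions: Dess–Martin periodinane, CH2Cl2, 0 °C → rt
Reagents that add atoms: none
Why: Non-basic Dess–Martin oxidation of the secondary alcohol, chosen so that the epimerisable C2 centre and the β-silyloxy group are not disturbed.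

Step 6
Reactants: 6 ring-A ketone
Product: 7 C6-hydroxymethylene ketone (enol of the C6-formyl ketone)
Conditions: LiN(iPr)2, THF, −78 °C; CF3CH2OCHO, −78 → 0 °C; AcOH
Reagents that add atoms: 2,2,2-trifluoroethyl formate, O=COCC(F)(F)F
Why: Kinetic deprotonation at the only α-methylene (C6), then Claisen-type C-formylation with the activated formate; the planar hydroxymethylene group activates C6 for step 7.

Step 7
Reactants: 7 hydroxymethylene ketone; 8 methyl acrylate
Product: 9 keto aldehyde ester (quaternary C6 bearing CHO cis to the C5 side chain and CH2CH2CO2Me trans to it)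
Conditions: Et3N, MeCN, 40 °C
Reagents that add atoms: none
Why: Amine-catalysed Michael addition of the β-keto aldehyde; the acrylate should approach C6 anti to the bulky C5 side chain, which sets the quaternary centre.

Step 8
Reactants: 9 keto aldehyde ester
Product: 11 keto spiro-δ-lactone, via hydroxy keto ester 10 (not isolated)
Conditions: NaBH4, MeOH/CH2Cl2, −78 °C; AcOH; then PPTS (cat.), toluene, 60 °C
Reagents that add atoms: none
Why: Chemoselective borohydride reduction of the aldehyde beside the hindered ketone, then acid-catalysed lactonisation of the δ-hydroxy ester closes the spiro-δ-lactone; no stereocentre changes.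

Step 9
Reactants: 11 keto spiro-δ-lactone
Product: 12 spiro-epoxide (oxirane oxygen on C7 cis to the C2 methyl and the C6–CH2O arm, C8 anti to them)
Conditions: Me3S+ I−, KN(SiMe3)2, THF, −20 → 0 °C
Reagents that add atoms: trimethylsulfonium iodide, C[S+](C)C.[I-]
Why: Corey–Chaykovsky epoxidation; the small, weakly basic sulfonium methylide should add irreversibly along the axial trajectory, anti to the axial C2 methyl and axial C6–CH2O groups on the other face, so the C7 oxygen ends cis to them.

Step 10
Reactants: 12 spiro-epoxide
Product: 13 C7 trimethylsilyl ether, C8 phenyl sulfide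
Conditions: PhSSiMe3, Bu4NF (5 mol %), THF, 0 °C → rt
Reagents that add atoms: (phenylthio)trimethylsilane, C[Si](C)(C)Sc1ccccc1
Why: Fluoride-initiated thiolate opening of the epoxide by SN2 at the primary C8, with silyl transfer to the alkoxide; C7 is untouched and the immediate silylation keeps the tertiary alkoxide from attacking the lactone.

Step 11
Reactants: 13 β-silyloxy sulfide
Product: 14 α-chloro sulfide (C8 bearing Cl and SPh)
Conditions: N-chlorosuccinimide, CCl4, rt
Reagents that add atoms: N-chlorosuccinimide, O=C1CCC(=O)N1Cl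
Why: α-Chlorination of the sulfide through the chlorosulfonium ion; C7 has no hydrogen, so no vinyl sulfide can form.

Step 12
Reactants: 15 methyl hydrogen (R)-3-methylglutarate
Product: 17 (4R)-4-methyltetrahydro-2H-pyran-2-one, via methyl (3R)-5-hydroxy-3-methylpentanoate 16 (not isolated)
Conditions: BH3·SMe2, THF, 0 °C → rt; MeOH; then TsOH (cat.), CH2Cl2, rt
Reagents that add atoms: none
Why: Chemoselective borane reduction of the acid beside the ester, then lactonisation; the lactone carbonyl is the former ester carbon (C12) and C10 is untouched.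

Step 13
Reactants: 18 methyl 2,2-dimethoxypropanoate
Product: 19 2,2-dimethoxypropanal
Conditions: iBu2AlH, CH2Cl2, −78 °C; aq Rochelle salt
Reagents that add atoms: none
Why: Partial reduction of the ester; the aluminium hemiacetal is held by chelation to an α-methoxy group until work-up.

Step 14
Reactants: 17 (4R)-lactone; 19 2,2-dimethoxypropanal
Product: 20 (3R,4R)-3-[(1S)-1-hydroxy-2,2-dimethoxypropyl]-4-methyltetrahydro-2H-pyran-2-one
Conditions: LiN(iPr)2, THF, −78 °C; then 19, −78 °C; AcOH
Reagents that add atoms: none
Why: Aldol addition of the lactone lithium enolate; attack anti to the C10 methyl sets C11 (3,4-trans), and the chair transition state of the ring-locked E-enolate with the bulky aldehyde substituent equatorial should give the anti aldol (C19).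

Step 15
Reactants: 20 aldol lactone
Product: 22 pseudo-ester diol (5-methoxy-5-methyl-γ-lactone with C19–OH cis to the C11 side chain and a free C16 primary alcohol), via ring-opened hydroxy acid 21 (not isolated)
Conditions: LiOH, THF/H2O, 0 °C; AcOH to pH 4–5; then PPTS (cat.), 4 Å MS, CH2Cl2, rt
Reagents that add atoms: lithium hydroxide, [Li+].[OH-]
Why: Saponification, then acid-catalysed intramolecular transketalisation in which the carboxylic acid captures the oxocarbenium ion of the ketal; this ties C12 into the γ-lactone pseudo-ester and frees the C16 and C19 hydroxyls without touching C11 or C19.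

Step 16
Reactants: 22 pseudo-ester diol
Product: 24 cis-fused bicyclic bis-lactone, via lactol 23 (not isolated)
Conditions: TEMPO (cat.), PhI(OAc)2, CH2Cl2, rt
Reagents that add atoms: none
Why: Oxidative lactonisation of a 1,5-diol (oxoammonium oxidation of the primary alcohol, lactol formation with the C19 hydroxyl, second oxidation); the cis relation of C11–H and C19–H gives the cis ring fusion.

Step 17
Reactants: 24 bicyclic bis-lactone
Product: 25 C9 (dimethylamino)methyl lactone
Conditions: LiN(SiMe3)2, THF, −78 °C; CH2=NMe2+ I−, −78 → 0 °C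
Reagents that add atoms: N,N-dimethylmethyleneiminium iodide, C=[N+](C)C.[I-]
Why: Kinetic deprotonation at the only α-methylene (C9) and Mannich reaction with Eschenmoser's salt; the tertiary ring-fusion C11–H should be slower to deprotonate.

Step 18
Reactants: 25 Mannich base
Product: 27 α-methylene bis-lactone, via trimethylammonium iodide 26 (not isolated)
Conditions: MeI, CH2Cl2, rt; then DBU, 0 °C
Reagents that add atoms: none
Why: Quaternisation and E1cB loss of trimethylamine give the exocyclic methylene on C9.

Step 19
Reactants: 27 α-methylene bis-lactone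
Product: 28 triethylsilyl ketene acetal (C9(CH3)=C16(OSiEt3)–O)
Conditions: RhCl(PPh3)3 (2 mol %), Et3SiH, toluene, 60 °C
Reagents that add atoms: triethylsilane, CC[SiH](CC)CC
Why: Rhodium-catalysed 1,4-hydrosilylation of the α-methylene lactone should give the ketene acetal regiospecifically at C9 without base, turning the methylene carbon into the C9 methyl.

Step 20
Reactants: 14 α-chloro sulfide; 28 triethylsilyl ketene acetal
Product: 31 C8-phenylthio bis(triethylsilyl) ether of chermebilaene B, via coupled δ-lactone 29 (not isolated), via silyl ortho ester 30 (not isolated)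
Conditions: Me3SiOTf, 2,6-di-tert-butyl-4-methylpyridine, 4 Å MS, CH2Cl2, −78 °C, then 0 °C
Reagents that add atoms: none
Why: Proposed new method: Me3SiOTf should abstract chloride from 14 to give the C8 thionium ion, which ketene acetal 28 attacks through C9 to give δ-lactone 29 (closest known reaction type: Lewis-acid phenylthioalkylation of silyl enol ethers and ketene acetals by α-chloro sulfides); the silyl triflate then activates the C16 carbonyl, the neighbouring C7–OSiMe3 oxygen adds to it and loses its silyl group (silyl ortho ester 30), and on warming the C14–OMe group ionises and is captured by the C16–OSiEt3 oxygen, the two C–O events being the intramolecular counterpart of silyl-triflate-catalysed acetalisation of carbonyl groups by silyl ethers. The tetrahydrofuran closes by the intermolecular C8–C9 bond followed by 5-exo-trig attack of oxygen on C16, and the dioxolane by 5-exo-trig attack of oxygen on the C14 oxocarbenium ion. C9 is controlled by the cis-fused bicycle of 28: the thionium ion should add to the convex face, anti to the pseudo-axial C11–C12 bond and the C10 methyl, so the C9 and C10 methyl groups end cis; C16 and C14 are dictated by the five-membered tethers, which reach one face only; C7 is already fixed in 14, and the uncontrolled sulfide centre at C8 is deleted in step 21. The step needs attack at C8 and not at the tertiary C7 (the risk with an epoxide under Lewis acid), which the sulfur-stabilised cation secures, and it needs C–C bond formation before the pseudo-ester ionises, which the temperature staging secures. The dissonant 1,4-relation between the C7 oxygen and the C16 acyl carbon is thus bridged by making C8 electrophilic while its oxygen nucleophile is already in place on C7.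

Step 21
Reactants: 31 C8-phenylthio cage
Product: 32 bis(triethylsilyl) ether of chermebilaene B
Conditions: Raney Ni (W-2), EtOH, rt
Reagents that add atoms: none
Why: Reductive desulfurisation removes the activating sulfide and leaves C8 as CH2; ortho ester, lactones and silyl ethers should be inert.

Step 22
Reactants: 32 bis(triethylsilyl) ether
Product: 33 chermebilaene B
Conditions: HF·pyridine, pyridine, THF, 0 °C → rt
Reagents that add atoms: none
Why: Fluoride cleavage of both triethylsilyl ethers under pyridine-buffered conditions that the caged ortho ester and the lactones should tolerate.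

**Compound list**

1 | (S)-(+)-carvone, (5S)-2-methyl-5-(prop-1-en-2-yl)cyclohex-2-en-1-one | CC1=CC[C@@H](CC1=O)C(C)=C | starting material
2 | (5S)-5-(2-hydroxypropan-2-yl)-2-methylcyclohex-2-en-1-one | CC1=CC[C@@H](CC1=O)C(C)(C)O | intermediate
3 | (1S,5S)-5-(2-hydroxypropan-2-yl)-2-methylcyclohex-2-en-1-ol (hydroxyl cis to the side chain) | CC1=CC[C@@H](C[C@@H]1O)C(C)(C)O | intermediate
4 | bis(triethylsilyl) ether of 3 | CC1=CC[C@@H](C[C@@H]1O[Si](CC)(CC)CC)C(C)(C)O[Si](CC)(CC)CC | intermediate
5 | ring-A alcohol, 2-methyl-3-(triethylsilyloxy)-5-[2-(triethylsilyloxy)propan-2-yl]cyclohexan-1-ol (2,3,5-cis, 1-OH trans) | C[C@H]1[C@@H](O[Si](CC)(CC)CC)C[C@@H](C(C)(C)O[Si](CC)(CC)CC)C[C@@H]1O | intermediate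
6 | ring-A ketone, 2-methyl-3-(triethylsilyloxy)-5-[2-(triethylsilyloxy)propan-2-yl]cyclohexan-1-one (2,3,5-cis) | C[C@H]1[C@@H](O[Si](CC)(CC)CC)C[C@@H](C(C)(C)O[Si](CC)(CC)CC)CC1=O | intermediate
7 | C6-hydroxymethylene derivative of 6 | C[C@H]1[C@@H](O[Si](CC)(CC)CC)C[C@@H](C(C)(C)O[Si](CC)(CC)CC)C(=CO)C1=O | intermediate
8 | methyl acrylate | C=CC(=O)OC | starting material
9 | keto aldehyde ester, methyl 3-[1-formyl-3-methyl-2-oxo-4-(triethylsilyloxy)-6-(2-(triethylsilyloxy)propan-2-yl)cyclohexyl]propanoate (formyl cis to the 6-substituent) | C[C@H]1[C@@H](O[Si](CC)(CC)CC)C[C@@H](C(C)(C)O[Si](CC)(CC)CC)[C@](C=O)(CCC(=O)OC)C1=O | intermediate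
10 | hydroxy keto ester (CH2OH in place of CHO in 9; not isolated) | C[C@H]1[C@@H](O[Si](CC)(CC)CC)C[C@@H](C(C)(C)O[Si](CC)(CC)CC)[C@](CO)(CCC(=O)OC)C1=O | intermediate
11 | keto spiro-δ-lactone, 8-methyl-9-(triethylsilyloxy)-11-[2-(triethylsilyloxy)propan-2-yl]-2-oxaspiro[5.5]undecane-3,7-dione | C[C@H]1[C@@H](O[Si](CC)(CC)CC)C[C@@H](C(C)(C)O[Si](CC)(CC)CC)[C@]2(CCC(=O)OC2)C1=O | intermediate
12 | spiro-epoxide of 11 (oxirane O on C7 cis to C2–CH3 and C6–CH2O) | C[C@H]1[C@@H](O[Si](CC)(CC)CC)C[C@@H](C(C)(C)O[Si](CC)(CC)CC)[C@]2(CCC(=O)OC2)[C@]13CO3 | intermediate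
13 | C7 trimethylsilyl ether, C8 phenyl sulfide | C[C@H]1[C@@H](O[Si](CC)(CC)CC)C[C@@H](C(C)(C)O[Si](CC)(CC)CC)[C@]2(CCC(=O)OC2)[C@]1(O[Si](C)(C)C)CSc1ccccc1 | intermediate
14 | α-chloro sulfide (C8 bearing Cl and SPh) | C[C@H]1[C@@H](O[Si](CC)(CC)CC)C[C@@H](C(C)(C)O[Si](CC)(CC)CC)[C@]2(CCC(=O)OC2)[C@]1(O[Si](C)(C)C)C(Cl)Sc1ccccc1 | intermediate
15 | methyl hydrogen (R)-3-methylglutarate, (3R)-5-methoxy-3-methyl-5-oxopentanoic acid | COC(=O)C[C@H](C)CC(=O)O | starting material
16 | methyl (3R)-5-hydroxy-3-methylpentanoate (not isolated) | COC(=O)C[C@H](C)CCO | intermediate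
17 | (4R)-4-methyltetrahydro-2H-pyran-2-one | C[C@@H]1CCOC(=O)C1 | intermediate
18 | methyl 2,2-dimethoxypropanoate | COC(=O)C(C)(OC)OC | starting material
19 | 2,2-dimethoxypropanal | CC(OC)(OC)C=O | intermediate
20 | (3R,4R)-3-[(1S)-1-hydroxy-2,2-dimethoxypropyl]-4-methyltetrahydro-2H-pyran-2-one | C[C@@H]1CCOC(=O)[C@H]1[C@H](O)C(C)(OC)OC | intermediate
21 | ring-opened hydroxy acid of 20 (not isolated) | OCC[C@@H](C)[C@@H](C(=O)O)[C@H](O)C(C)(OC)OC | intermediate
22 | pseudo-ester diol, 4-hydroxy-3-(4-hydroxybutan-2-yl)-5-methoxy-5-methyldihydrofuran-2(3H)-one (3,4-cis) | OCC[C@@H](C)[C@H]1C(=O)OC(C)(OC)[C@H]1O | intermediate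
23 | δ-lactol of 22 (not isolated) | OC1C[C@@H](C)[C@H]2C(=O)OC(C)(OC)[C@H]2O1 | intermediate
24 | cis-fused bicyclic bis-lactone (δ-lactone C16(=O)–O–C19 fused to the 5-methoxy-5-methyl-γ-lactone) | O=C1C[C@@H](C)[C@H]2C(=O)OC(C)(OC)[C@H]2O1 | intermediate
25 | C9 (dimethylamino)methyl derivative of 24 | O=C1C(CN(C)C)[C@@H](C)[C@H]2C(=O)OC(C)(OC)[C@H]2O1 | intermediate
26 | trimethylammonium iodide of 25 (not isolated) | O=C1C(C[N+](C)(C)C)[C@@H](C)[C@H]2C(=O)OC(C)(OC)[C@H]2O1.[I-] | intermediate
27 | α-methylene bis-lactone | O=C1C(=C)[C@@H](C)[C@H]2C(=O)OC(C)(OC)[C@H]2O1 | intermediate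
28 | triethylsilyl ketene acetal of the δ-lactone (C9(CH3)=C16) | CC1=C(O[Si](CC)(CC)CC)O[C@@H]2C(C)(OC)OC(=O)[C@@H]2[C@@H]1C | intermediate
29 | C8–C9 coupled δ-lactone (not isolated in step 20) | C[C@H]1[C@@H](O[Si](CC)(CC)CC)C[C@@H](C(C)(C)O[Si](CC)(CC)CC)[C@]2(CCC(=O)OC2)[C@]1(O[Si](C)(C)C)C(Sc1ccccc1)[C@@]3(C)C(=O)O[C@@H]4C(C)(OC)OC(=O)[C@@H]4[C@@H]3C | intermediate
30 | silyl ortho ester with the tetrahydrofuran closed (not isolated) | C[C@H]1[C@@H](O[Si](CC)(CC)CC)C[C@@H](C(C)(C)O[Si](CC)(CC)CC)[C@]2(CCC(=O)OC2)[C@]12C(Sc3ccccc3)[C@]1(C)[C@@H](C)[C@H]3C(=O)OC(C)(OC)[C@H]3O[C@]1(O[Si](CC)(CC)CC)O2 | intermediate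
31 | C8-phenylthio bis(triethylsilyl) ether of chermebilaene B | C[C@H]1[C@@H](O[Si](CC)(CC)CC)C[C@@H](C(C)(C)O[Si](CC)(CC)CC)[C@]2(CCC(=O)OC2)[C@]12C(Sc3ccccc3)[C@]1(C)[C@@H](C)[C@H]3C(=O)O[C@@]4(C)O[C@@]1(O[C@@H]34)O2 | intermediate
32 | bis(triethylsilyl) ether of chermebilaene B | C[C@H]1[C@@H](O[Si](CC)(CC)CC)C[C@@H](C(C)(C)O[Si](CC)(CC)CC)[C@]2(CCC(=O)OC2)[C@]12C[C@]1(C)[C@@H](C)[C@H]3C(=O)O[C@@]4(C)O[C@@]1(O[C@@H]34)O2 | intermediate
33 | chermebilaene B | C[C@H]1[C@@H](O)C[C@@H](C(C)(C)O)[C@]2(CCC(=O)OC2)[C@]12C[C@]1(C)[C@@H](C)[C@H]3C(=O)O[C@@]4(C)O[C@@]1(O[C@@H]34)O2 | target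

**Step count and risks**

Total steps: 22. Longest linear sequence: 14 steps (steps 1–11 and 20–22; the right half takes steps 12–19).

Steps most likely to fail:

Step 20 (labelled). After the C8–C9 bond has formed the sequence may stall or divert. Closure of the tetrahydrofuran needs a hindered tertiary silyl ether to add to a hindered lactone carbonyl, and silyl ortho ester 30 may reopen toward translactonised material instead of closing the cage. The fallback sets out from 14 and 28. The C–C bond alone is made by the known ZnBr2-catalysed phenylthioalkylation (CH2Cl2, −40 °C) and the coupled δ-lactone 29 is isolated. Raney Ni in EtOH then gives the desulfurised coupled lactone F1, and HF·pyridine gives the triol lactone pseudo-ester F2. The cage is closed under thermodynamic control by acid-catalysed ortho ester formation (camphorsulfonic acid, benzene, 4 Å MS, 60 °C): the free C7 hydroxyl adds to the lactone carbonyl and the resulting hemi-ortho ester hydroxyl replaces methanol at C14. This comes back to the route at 33.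

Step 9. The doubly flanked ketone may not accept the ylide, or may enolise toward C2, with epimerisation of the axial methyl or β-elimination of the C3 silyloxy group. The fallback sets out from 10, which is isolated after the borohydride stage of step 8 instead of being lactonised. Takai–Lombardo methylenation (Zn, CH2Br2, TiCl4, THF/CH2Cl2) gives the methylene hydroxy ester F3 without base. Hydroxyl-directed epoxidation (VO(acac)2, tBuOOH, CH2Cl2) from the C6–CH2OH group delivers oxygen to the face it occupies and gives the epoxy hydroxy ester F4 with the same C7 configuration. Lactonisation (DBU cat., toluene, 60 °C) comes back to the route at 12.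

Step 17. Deprotonation may occur at the ring-fusion carbon C11 of the γ-lactone in competition with C9, followed by β-elimination of the C19 oxygen and opening of the δ-lactone. The fallback sets out from 22 and avoids enolate chemistry. Oxidation with TEMPO and a single equivalent of PhI(OAc)2 is stopped at lactol 23, which is isolated. Amine-catalysed α-methylenation of its open hydroxy aldehyde form (aq CH2O, pyrrolidine, propionic acid, iPrOH, 45 °C) gives the α-methylene lactol F5. Oxidation of the lactol (TEMPO, PhI(OAc)2, CH2Cl2) comes back to the route at 27.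

**Further compounds**

F1 | step 20 | desulfurised coupled δ-lactone (29 with CH2 at C8) | C[C@H]1[C@@H](O[Si](CC)(CC)CC)C[C@@H](C(C)(C)O[Si](CC)(CC)CC)[C@]2(CCC(=O)OC2)[C@]1(O[Si](C)(C)C)C[C@@]3(C)C(=O)O[C@@H]4C(C)(OC)OC(=O)[C@@H]4[C@@H]3C
F2 | step 20 | triol lactone pseudo-ester (F1 without silyl groups) | C[C@H]1[C@@H](O)C[C@@H](C(C)(C)O)[C@]2(CCC(=O)OC2)[C@]1(O)C[C@@]3(C)C(=O)O[C@@H]4C(C)(OC)OC(=O)[C@@H]4[C@@H]3C
F3 | step 9 | methylene hydroxy ester (C7=CH2 in place of C7=O in 10) | C[C@H]1[C@@H](O[Si](CC)(CC)CC)C[C@@H](C(C)(C)O[Si](CC)(CC)CC)[C@](CO)(CCC(=O)OC)C1=C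
F4 | step 9 | epoxy hydroxy ester (oxirane O cis to the C6–CH2OH group) | C[C@H]1[C@@H](O[Si](CC)(CC)CC)C[C@@H](C(C)(C)O[Si](CC)(CC)CC)[C@](CO)(CCC(=O)OC)[C@]13CO3
F5 | step 17 | α-methylene lactol (C9=CH2 derivative of 23) | OC1C(=C)[C@@H](C)[C@H]2C(=O)OC(C)(OC)[C@H]2O1
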